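**Retrosynthetic overview**
- The epoxide is made last, by Shi epoxidation of the C3=C4 E-alkene of the 14-membered triene lactone.
- The 14-membered ring is closed at C2–C3 by a nickel-mediated reductive coupling in which a primary C2 radical is captured by an E-alkenylnickel at C3. The radical sits next to the lactone, where the acrylate cannot trap it.
- The γ-lactone and the C14 and C1 stereocentres come from an indium Barbier allylation of an α-hydroxy aldehyde with a (Z)-2-(bromomethyl)enoate, followed by lactonisation.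
- C7 is set by CBS reduction of an enone made from an alkenyllithium (C8) and an aldehyde (C7). C12/C13 come from a Brown (Z)-crotylboration, and the C4 methyl and E-alkene from a Negishi carboalumination.
- Ring order: γ-lactone, then 14-membered carbocycle, then epoxide.

Assumption: atoms carry cembrane numbers (C1 = ring carbon bearing the acrylate unit, C14 = lactone carbinol carbon, C13 = acetoxy carbon, C12, C8 and C4 = branch carbons, C3–C4 = epoxide, C7 = carbinol), so the given SMILES reads 1S,3R,4R,7R,12S,13R,14R.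

**Route**

Step 1
Reactants: 1 pent-4-yn-1-ol
Product: 3 (E)-5-iodo-4-methylpent-4-en-1-ol, via alkenylalane 2 (not isolated)
Conditions: AlMe3 (3 equiv), Cp2ZrCl2 (0.25 equiv), CH2Cl2, 0 °C to rt; then I2, THF, −30 °C; aq. K2CO3
Reagents that add atoms: trimethylaluminium C[Al](C)C; iodine II
Why: Negishi zirconium-catalysed carboalumination adds Me and Al syn across the terminal alkyne with Al at the terminus, and iodinolysis with retention gives the E-alkenyl iodide that fixes the later C3=C4 geometry.

Step 2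
Reactants: 3 (E)-5-iodo-4-methylpent-4-en-1-ol
Product: 4 (E)-5-iodo-4-methylpent-4-enal
Conditions: DMP, CH2Cl2, rt
Reagents that add atoms: none
Why: Dess–Martin oxidation of a primary alcohol to the aldehyde leaves the alkenyl iodide untouched and creates no stereocentre.

Step 3
Reactants: 5 2-[(tert-butyldimethylsilyl)oxy]acetaldehyde; 6 methyl acrylate
Product: 7 methyl 4-[(tert-butyldimethylsilyl)oxy]-3-hydroxy-2-methylidenebutanoate (racemic)
Conditions: DABCO (0.3 equiv), neat, rt, 3 d
Reagents that add atoms: none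
Why: Morita–Baylis–Hillman reaction of an α-silyloxy aldehyde with an acrylate; the carbinol centre is racemic but is erased in step 4.

Step 4
Reactants: 7 methyl 4-[(tert-butyldimethylsilyl)oxy]-3-hydroxy-2-methylidenebutanoate
Product: 8 methyl (Z)-2-(bromomethyl)-4-[(tert-butyldimethylsilyl)oxy]but-2-enoate
Conditions: NBS, Me2S, CH2Cl2, 0 °C to rt
Reagents that add atoms: N-bromosuccinimide O=C1CCC(=O)N1Br
Why: Corey–Kim-type activation of the allylic alcohol and bromide attack with allylic transposition (SN2′) gives the conjugated trisubstituted (Z)-2-(bromomethyl)enoate under neutral conditions that spare the silyl ether.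

Step 5
Reactants: 9 2,2-dimethoxyacetaldehyde; 10 cis-but-2-ene
Product: 13 (2R,3S)-1,1-dimethoxy-3-methylpent-4-en-2-ol, via (Z)-crotylpotassium 11 (not isolated), via (Z)-crotylbis(isopinocampheyl)borane 12 (not isolated)
Conditions: 10, KOtBu, n-BuLi, THF, −78 to −45 °C; (+)-Ipc2BOMe, −78 °C; BF3·OEt2; anhydrous 9, −78 °C; then NaOH, H2O2
Reagents that add atoms: none
Why: Brown crotylboration through a chair transition state, in which the Z-crotyl geometry gives the syn methyl/hydroxyl pair (C12/C13) and the isopinocampheyl groups of (+)-Ipc2BOMe direct attack to the Re face of the aldehyde, setting 2R,3S.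

Step 6
Reactants: 13 (2R,3S)-1,1-dimethoxy-3-methylpent-4-en-2-ol
Product: 14 triethyl{[(2R,3S)-1,1-dimethoxy-3-methylpent-4-en-2-yl]oxy}silane
Conditions: TESCl, imidazole, CH2Cl2, 0 °C
Reagents that add atoms: chlorotriethylsilane CC[Si](Cl)(CC)CC
Why: Silylation protects the C13 hydroxyl through the organolithium and oxidation steps with a group that is removed together with the acetal in step 10.

Step 7
Reactants: 14 triethyl{[(2R,3S)-1,1-dimethoxy-3-methylpent-4-en-2-yl]oxy}silane; 15 2,3-dibromoprop-1-ene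
Product: 17 {[(2R,3S)-7-bromo-1,1-dimethoxy-3-methyloct-7-en-2-yl]oxy}triethylsilane, via B-alkyl-9-BBN 16 (not isolated)
Conditions: 9-BBN, THF, 0 °C to rt; then LiOtBu, CuI (10 mol %), 15, THF, rt
Reagents that add atoms: none
Why: Anti-Markovnikov hydroboration followed by copper-catalysed allyl–alkyl coupling of the alkylborane ate complex at the allylic C–Br bond of 15 (SN2 and SN2′ give the same 2-bromoalkene), while the alkenyl C–Br bond is inert to copper.

Step 8
Reactants: 17 {[(2R,3S)-7-bromo-1,1-dimethoxy-3-methyloct-7-en-2-yl]oxy}triethylsilane; 4 (E)-5-iodo-4-methylpent-4-enal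
Product: 19 (1E,10S,11R)-1-iodo-12,12-dimethoxy-2,10-dimethyl-6-methylidene-11-[(triethylsilyl)oxy]dodec-1-en-5-ol (both C5 epimers), via alkenyllithium 18 (not isolated)
Conditions: t-BuLi (2.1 equiv), Et2O, −78 °C; then 4, −78 °C; aq. work-up
Reagents that add atoms: none
Why: Bromine–lithium exchange and 1,2-addition of the alkenyllithium to the aldehyde at −78 °C, which is faster than iodine–lithium exchange; the new carbinol (C7) is formed unselectively and is oxidised in step 9.

Step 9
Reactants: 19 (1E,10S,11R)-1-iodo-12,12-dimethoxy-2,10-dimethyl-6-methylidene-11-[(triethylsilyl)oxy]dodec-1-en-5-ol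
Product: 20 (1E,10S,11R)-1-iodo-12,12-dimethoxy-2,10-dimethyl-6-methylidene-11-[(triethylsilyl)oxy]dodec-1-en-5-one
Conditions: DMP, pyridine, CH2Cl2, 0 °C to rt
Reagents that add atoms: none
Why: Dess–Martin oxidation converges both epimers to the 2-alkyl enone, which also serves as the masked form of the C7 alcohol until the reagent-controlled reduction in step 13.

Step 10
Reactants: 20 (1E,10S,11R)-1-iodo-12,12-dimethoxy-2,10-dimethyl-6-methylidene-11-[(triethylsilyl)oxy]dodec-1-en-5-one; 8 methyl (Z)-2-(bromomethyl)-4-[(tert-butyldimethylsilyl)oxy]but-2-enoate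
Product: 23 (4R,5R)-4-{[(tert-butyldimethylsilyl)oxy]methyl}-5-[(1R,2S,10E)-1-hydroxy-11-iodo-2,10-dimethyl-6-methylidene-7-oxoundec-10-en-1-yl]-3-methylideneoxolan-2-one, via hydroxy aldehyde 21 (not isolated), via hydroxy ester 22 (not isolated)
Conditions: TFA/H2O (9:1), 0 °C to rt, concentrate; then 8, In powder, THF/H2O (1:1), rt; then TsOH·H2O (cat.), CH2Cl2, rt
Reagents that add atoms: water O
Why: Acid removes the acetal and the TES group, then an indium Barbier allylation in water sets C14 syn to the free C13 hydroxyl by chelation and C1 syn to C14 through a chair transition state of the Z-allylindium reacting at its γ-carbon, and acid-catalysed lactonisation of the γ-hydroxy ester closes the cis-α-methylene-γ-butyrolactone (first ring).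

Step 11
Reactants: 23 the lactone alcohol of step 10
Product: 24 (1R,2S,10E)-1-[(2R,3R)-3-{[(tert-butyldimethylsilyl)oxy]methyl}-4-methylidene-5-oxooxolan-2-yl]-11-iodo-2,10-dimethyl-6-methylidene-7-oxoundec-10-en-1-yl acetate
Conditions: Ac2O, pyridine, DMAP (cat.), CH2Cl2, 0 °C to rt
Reagents that add atoms: acetic anhydride CC(=O)OC(C)=O
Why: Acylation of the only free hydroxyl (C13) installs the acetate of the target without touching a stereocentre.

Step 12
Reactants: 24 the acetate of step 11
Product: 25 (1R,2S,10E)-1-[(2R,3S)-3-(bromomethyl)-4-methylidene-5-oxooxolan-2-yl]-11-iodo-2,10-dimethyl-6-methylidene-7-oxoundec-10-en-1-yl acetate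
Conditions: Ph3PBr2, CH2Cl2, rt
Reagents that add atoms: dibromotriphenylphosphorane BrP(Br)(c1ccccc1)(c1ccccc1)c1ccccc1
Why: Direct conversion of the primary silyl ether into the bromide (bromophosphonium activation of the ether oxygen, then SN2 by bromide) gives the C2 halide; the descriptor at the ring carbon changes only because of CIP priorities.

Step 13
Reactants: 25 the bromide of step 12
Product: 26 (1R,2S,7R,10E)-1-[(2R,3S)-3-(bromomethyl)-4-methylidene-5-oxooxolan-2-yl]-7-hydroxy-11-iodo-2,10-dimethyl-6-methylideneundec-10-en-1-yl acetate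
Conditions: (S)-2-methyl-CBS-oxazaborolidine (0.3 equiv), catecholborane (1.5 equiv), toluene, −78 °C; MeOH quench
Reagents that add atoms: none
Why: Corey–Bakshi–Shibata reduction in which the 2-alkylvinyl group acts as the large substituent, so the (S)-catalyst delivers hydride to give the 7R allylic alcohol, while catecholborane at −78 °C leaves the lactone, acetate and halides alone.

Step 14
Reactants: 26 the bromo iodo allylic alcohol of step 13
Product: 27 (1S,3E,7R,12S,13R,14R)-13-acetoxy-7-hydroxycembra-3,8(19),15(17)-trien-16,14-olide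
Conditions: NiBr2(dme) (0.5 equiv), 4,4′-di-tert-butyl-2,2′-bipyridine (0.6 equiv), Mn powder (5 equiv), NaI (0.5 equiv), DMA, 45 °C, 26 added over 12 h (final 2 mM)
Reagents that add atoms: none
Why: Proposed new method: intramolecular nickel-catalysed reductive cross-electrophile coupling, in which zerovalent nickel inserts into the C3–I bond to give an alkenylnickel iodide (divalent nickel), monovalent nickel abstracts the halogen at C2 (after Br/I exchange by NaI) to give a primary alkyl radical that is captured by the alkenylnickel on the same chain, and reductive elimination from trivalent nickel forms C2–C3 with retention of the E geometry; the radical sits one carbon from the lactone, where attack on the acrylate would be 3-exo or 4-endo and unproductive, and slow addition keeps both chain ends on nickel; the closest known reaction type is the intermolecular nickel-catalysed reductive coupling of primary alkyl bromides with alkenyl halides using manganese, together with nickel-mediated reductive macrocyclisations of dihalides.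

Step 15
Reactants: 27 the macrocyclic triene of step 14
Product: 28 (1S,3R,4R,7R,12S,13R,14R)-13-acetoxy-3,4-epoxy-7-hydroxycembra-8(19),15(17)-dien-16,14-olide (CNP0230083.2)
Conditions: D-fructose-derived Shi ketone (0.3 equiv), KHSO5 (as 2KHSO5·KHSO4·K2SO4), K2CO3, Bu4NHSO4 (cat.), MeCN/CH2(OMe)2/aq. Na2B4O7 buffer (pH 10.5), 0 °C
Reagents that add atoms: potassium peroxymonosulfate [K+].[O-]S(=O)(=O)OO
Why: Shi asymmetric epoxidation, in which the chiral dioxirane attacks the most electron-rich trisubstituted E-alkene through a spiro transition state to give the 3R,4R epoxide, while the 1,1-disubstituted alkene and the acrylate react far more slowly.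

**Compound list**

1 | pent-4-yn-1-ol | C#CCCCO | starting material
2 | dimethyl[(E)-5-(dimethylalumanyloxy)-2-methylpent-1-en-1-yl]alumane (formed in the flask) | C[Al](C)OCCC/C(C)=C/[Al](C)C | intermediate
3 | (E)-5-iodo-4-methylpent-4-en-1-ol | OCCC/C(C)=C/I | intermediate
4 | (E)-5-iodo-4-methylpent-4-enal | O=CCC/C(C)=C/I | intermediate
5 | 2-[(tert-butyldimethylsilyl)oxy]acetaldehyde (TBS-protected glycolaldehyde) | CC(C)(C)[Si](C)(C)OCC=O | starting material
6 | methyl acrylate | C=CC(=O)OC | starting material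
7 | methyl 4-[(tert-butyldimethylsilyl)oxy]-3-hydroxy-2-methylidenebutanoate (racemic) | COC(=O)C(=C)C(O)CO[Si](C)(C)C(C)(C)C | intermediate
8 | methyl (Z)-2-(bromomethyl)-4-[(tert-butyldimethylsilyl)oxy]but-2-enoate | COC(=O)/C(CBr)=C/CO[Si](C)(C)C(C)(C)C | intermediate
9 | 2,2-dimethoxyacetaldehyde | COC(OC)C=O | starting material
10 | cis-but-2-ene | C/C=C\C | starting material
11 | (Z)-but-2-en-1-ylpotassium (formed in the flask) | C/C=C\C[K] | intermediate
12 | (Z)-but-2-en-1-ylbis[(1S,2R,3S,5S)-2,6,6-trimethylbicyclo[3.1.1]heptan-3-yl]borane (formed in the flask) | C/C=C\CB([C@H]1C[C@H]2C[C@@H]([C@@H]1C)C2(C)C)[C@H]1C[C@H]2C[C@@H]([C@@H]1C)C2(C)C | intermediate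
13 | (2R,3S)-1,1-dimethoxy-3-methylpent-4-en-2-ol | COC(OC)[C@H](O)[C@@H](C)C=C | intermediate
14 | triethyl{[(2R,3S)-1,1-dimethoxy-3-methylpent-4-en-2-yl]oxy}silane | COC(OC)[C@H](O[Si](CC)(CC)CC)[C@@H](C)C=C | intermediate
15 | 2,3-dibromoprop-1-ene | C=C(Br)CBr | starting material
16 | 9-[(3S,4R)-5,5-dimethoxy-3-methyl-4-[(triethylsilyl)oxy]pentyl]-9-borabicyclo[3.3.1]nonane (formed in the flask) | COC(OC)[C@H](O[Si](CC)(CC)CC)[C@@H](C)CCB1C2CCCC1CCC2 | intermediate
17 | {[(2R,3S)-7-bromo-1,1-dimethoxy-3-methyloct-7-en-2-yl]oxy}triethylsilane | COC(OC)[C@H](O[Si](CC)(CC)CC)[C@@H](C)CCCC(Br)=C | intermediate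
18 | [(6S,7R)-8,8-dimethoxy-6-methyl-7-[(triethylsilyl)oxy]oct-1-en-2-yl]lithium (formed in the flask) | COC(OC)[C@H](O[Si](CC)(CC)CC)[C@@H](C)CCCC([Li])=C | intermediate
19 | (1E,10S,11R)-1-iodo-12,12-dimethoxy-2,10-dimethyl-6-methylidene-11-[(triethylsilyl)oxy]dodec-1-en-5-ol (both C5 epimers) | COC(OC)[C@H](O[Si](CC)(CC)CC)[C@@H](C)CCCC(=C)C(O)CC/C(C)=C/I | intermediate
20 | (1E,10S,11R)-1-iodo-12,12-dimethoxy-2,10-dimethyl-6-methylidene-11-[(triethylsilyl)oxy]dodec-1-en-5-one | COC(OC)[C@H](O[Si](CC)(CC)CC)[C@@H](C)CCCC(=C)C(=O)CC/C(C)=C/I | intermediate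
21 | (2R,3S,11E)-2-hydroxy-12-iodo-3,11-dimethyl-7-methylidene-8-oxododec-11-enal (formed in the flask) | O=C[C@H](O)[C@@H](C)CCCC(=C)C(=O)CC/C(C)=C/I | intermediate
22 | methyl (3R,4R,5R,6S,14E)-3-{[(tert-butyldimethylsilyl)oxy]methyl}-4,5-dihydroxy-15-iodo-6,14-dimethyl-2,10-dimethylidene-11-oxopentadec-14-enoate (formed in the flask) | COC(=O)C(=C)[C@H](CO[Si](C)(C)C(C)(C)C)[C@@H](O)[C@H](O)[C@@H](C)CCCC(=C)C(=O)CC/C(C)=C/I | intermediate
23 | (4R,5R)-4-{[(tert-butyldimethylsilyl)oxy]methyl}-5-[(1R,2S,10E)-1-hydroxy-11-iodo-2,10-dimethyl-6-methylidene-7-oxoundec-10-en-1-yl]-3-methylideneoxolan-2-one | CC(C)(C)[Si](C)(C)OC[C@H]1C(=C)C(=O)O[C@H]1[C@H](O)[C@@H](C)CCCC(=C)C(=O)CC/C(C)=C/I | intermediate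
24 | (1R,2S,10E)-1-[(2R,3R)-3-{[(tert-butyldimethylsilyl)oxy]methyl}-4-methylidene-5-oxooxolan-2-yl]-11-iodo-2,10-dimethyl-6-methylidene-7-oxoundec-10-en-1-yl acetate | CC(C)(C)[Si](C)(C)OC[C@H]1C(=C)C(=O)O[C@H]1[C@H](OC(C)=O)[C@@H](C)CCCC(=C)C(=O)CC/C(C)=C/I | intermediate
25 | (1R,2S,10E)-1-[(2R,3S)-3-(bromomethyl)-4-methylidene-5-oxooxolan-2-yl]-11-iodo-2,10-dimethyl-6-methylidene-7-oxoundec-10-en-1-yl acetate | BrC[C@H]1C(=C)C(=O)O[C@H]1[C@H](OC(C)=O)[C@@H](C)CCCC(=C)C(=O)CC/C(C)=C/I | intermediate
26 | (1R,2S,7R,10E)-1-[(2R,3S)-3-(bromomethyl)-4-methylidene-5-oxooxolan-2-yl]-7-hydroxy-11-iodo-2,10-dimethyl-6-methylideneundec-10-en-1-yl acetate | BrC[C@H]1C(=C)C(=O)O[C@H]1[C@H](OC(C)=O)[C@@H](C)CCCC(=C)[C@H](O)CC/C(C)=C/I | intermediate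
27 | (1S,3E,7R,12S,13R,14R)-13-acetoxy-7-hydroxycembra-3,8(19),15(17)-trien-16,14-olide | C=C1CCC[C@H](C)[C@@H](OC(C)=O)[C@@H]2OC(=O)C(=C)[C@@H]2C/C=C(C)/CC[C@H]1O | intermediate
28 | (1S,3R,4R,7R,12S,13R,14R)-13-acetoxy-3,4-epoxy-7-hydroxycembra-8(19),15(17)-dien-16,14-olide (CNP0230083.2) | C=C1CCC[C@H](C)[C@@H](OC(C)=O)[C@@H]2OC(=O)C(=C)[C@@H]2C[C@H]2O[C@]2(C)CC[C@H]1O | target

**Step count and risks**

Total steps: 15. Longest linear sequence: 11 steps (steps 5 to 15); steps 1–2 and 3–4 are side branches that enter at steps 8 and 10.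

The three steps most likely to fail:

Step 14 (ring closure). The risks are oligomerisation, simple reduction of the C2–Br bond, a 1,2-shift of the acrylate carbon through 3-exo closure of the C2 radical, and binding of zerovalent nickel to the α-methylene lactone. The fallback closes the same bond by a polar route; it sets out from 25 and comes back at 27. Zinc insertion into the C–Br bond of 25 (Zn dust, LiCl, THF, 40 °C) gives the alkylzinc bromide bromo({(2R,3S)-2-[(1R,2S,10E)-1-acetoxy-11-iodo-2,10-dimethyl-6-methylidene-7-oxoundec-10-en-1-yl]-4-methylidene-5-oxooxolan-3-yl}methyl)zinc F1. Intramolecular Negishi coupling with the alkenyl iodide (Pd2(dba)3, tri(2-furyl)phosphine, THF/DMA, 2 mM, 50 °C) then gives the macrocyclic enone (1S,3E,12S,13R,14R)-13-acetoxy-7-oxocembra-3,8(19),15(17)-trien-16,14-olide F2. CBS reduction under the conditions of step 13 converts F2 into 27.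

Step 15 (epoxidation). The macrocycle may expose only one face of the C3=C4 alkene and override the catalyst, and the C7 hydroxyl can open the epoxide transannularly. The fallback delivers oxygen to the face opposite to the one an electrophile attacks; it sets out from 27 and comes back at 28. Silylation (TESCl, imidazole, CH2Cl2) gives the silyl ether (1S,3E,7R,12S,13R,14R)-13-acetoxy-7-[(triethylsilyl)oxy]cembra-3,8(19),15(17)-trien-16,14-olide F3. NBS in THF/H2O at 0 °C gives the bromohydrin (1S,3S,4R,7R,12S,13R,14R)-13-acetoxy-3-bromo-4-hydroxy-7-[(triethylsilyl)oxy]cembra-8(19),15(17)-dien-16,14-olide F4, with water entering at the tertiary carbon anti to bromine. Cs2CO3 in MeCN closes it with inversion at C3 to the protected epoxide (1S,3R,4R,7R,12S,13R,14R)-13-acetoxy-3,4-epoxy-7-[(triethylsilyl)oxy]cembra-8(19),15(17)-dien-16,14-olide F5. TBAF buffered with AcOH (THF, 0 °C) then gives 28.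

Step 10 (hydrolysis, Barbier allylation, lactonisation). The α-hydroxy aldehyde 21 is labile, three relationships (C13/C14, C14/C1, γ- versus δ-lactone) must all go the right way, and the allylindium from 8 could lose silyloxide by 1,4-elimination. The fallback replaces the Barbier reaction by a Lewis-acid-mediated allylstannane addition through an open transition state; it sets out from 8 and 20 and comes back at 22, which lactonises to 23 as in step 10. Bu3SnLi (THF, −78 °C) converts 8 into the allylstannane methyl (Z)-4-[(tert-butyldimethylsilyl)oxy]-2-[(tributylstannyl)methyl]but-2-enoate F6. Compound 20 is hydrolysed to crude 21 (TFA/H2O), and MgBr2·OEt2 in CH2Cl2 at −20 °C then promotes addition of F6 to the magnesium chelate of 21. Chelation gives the C13/C14 syn diol and the antiperiplanar open transition state gives the C14/C1 syn relationship, so the product is 22.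

Further compounds

F1 | step 14 | bromo({(2R,3S)-2-[(1R,2S,10E)-1-acetoxy-11-iodo-2,10-dimethyl-6-methylidene-7-oxoundec-10-en-1-yl]-4-methylidene-5-oxooxolan-3-yl}methyl)zinc | Br[Zn]C[C@H]1C(=C)C(=O)O[C@H]1[C@H](OC(C)=O)[C@@H](C)CCCC(=C)C(=O)CC/C(C)=C/I
F2 | step 14 | (1S,3E,12S,13R,14R)-13-acetoxy-7-oxocembra-3,8(19),15(17)-trien-16,14-olide | C=C1CCC[C@H](C)[C@@H](OC(C)=O)[C@@H]2OC(=O)C(=C)[C@@H]2C/C=C(C)/CCC1=O
F3 | step 15 | (1S,3E,7R,12S,13R,14R)-13-acetoxy-7-[(triethylsilyl)oxy]cembra-3,8(19),15(17)-trien-16,14-olide | C=C1CCC[C@H](C)[C@@H](OC(C)=O)[C@@H]2OC(=O)C(=C)[C@@H]2C/C=C(C)/CC[C@H]1O[Si](CC)(CC)CC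
F4 | step 15 | (1S,3S,4R,7R,12S,13R,14R)-13-acetoxy-3-bromo-4-hydroxy-7-[(triethylsilyl)oxy]cembra-8(19),15(17)-dien-16,14-olide | C=C1CCC[C@H](C)[C@@H](OC(C)=O)[C@@H]2OC(=O)C(=C)[C@@H]2C[C@H](Br)[C@](C)(O)CC[C@H]1O[Si](CC)(CC)CC
F5 | step 15 | (1S,3R,4R,7R,12S,13R,14R)-13-acetoxy-3,4-epoxy-7-[(triethylsilyl)oxy]cembra-8(19),15(17)-dien-16,14-olide | C=C1CCC[C@H](C)[C@@H](OC(C)=O)[C@@H]2OC(=O)C(=C)[C@@H]2C[C@H]2O[C@]2(C)CC[C@H]1O[Si](CC)(CC)CC
F6 | step 10 | methyl (Z)-4-[(tert-butyldimethylsilyl)oxy]-2-[(tributylstannyl)methyl]but-2-enoate | COC(=O)/C(C[Sn](CCCC)(CCCC)CCCC)=C/CO[Si](C)(C)C(C)(C)C
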